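The data stem from a simulated flask from invented constants.

If a single-handed catalyst cannot tell two mirror images apart, both fall together and the excess of right-handed over left-handed substrate stays at zero. That symmetric case, zero excess, lies at s = 1 on the scale of the **selectivity factor** s, defined from L and R, the fractions of left-handed and right-handed substrate still left of their own charges:

s = ln L / ln R, so L/R = R^(s − 1)

the same everywhere: left-handed substrate 35 mM; right-handed substrate 35 mM; precatalyst 0.70 mM
- delta: partner 35 mM; protic impurity 7 mM; run made earlier
- eta: partner 140 mM; protic impurity 7 mM; run made earlier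
- flask: partner 70.0 mM; protic impurity 7.00 mM; time 5.0 d

| run | time / d | right-handed substrate / % | left-handed substrate / % | left-handed product / % |
|---|---|---|---|---|
| delta | 0.625 | 50 | 46 | 3 |
| delta | 1.25 | 48 | 41 | 8 |
| delta | 1.67 | 49 | 37 | 10 |
| delta | 2.50 | 51 | 27 | 18 |
| delta | 3.00 | 50 | 25 | 21 |
| eta | 0.250 | 51 | 37 | 10 |
| eta | 0.417 | 48 | 29 | 21 |
| eta | 0.833 | 44 | 5 | 36 |
| eta | 1.67 | 32 | 0 | 41 |
| eta | 3.00 | 19 | 0 | 42 |

(standard deviation of a reading: 1.5 percentage points)

- free catalyst is single-handed; left-handed substrate and right-handed substrate are mirror images of each other, charged as a racemate, each of them at the stated concentration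

- whether the excess of right-handed substrate over left-handed substrate among what is left of the two reaches 90% by 5.0 d (yes / no)
- the highest excess of right-handed substrate over left-handed substrate among what is left of the two up to 5.0 d

At s = 1 the excess never moves. At the other extreme, right-handed substrate stands untouched until the wanted excess, with left-handed substrate at 2.63% of the two together. The eta run at 0.833 d places this chemistry between them, as a reading loosened by the small loss of right-handed substrate:

s = −2.30 / −0.128 = 18.0

With s held at this reading, the wanted excess falls at right-handed substrate 42.1% and left-handed substrate 2.21%, and L/R keeps falling after that. The time remains. The delta run loses left-handed substrate at 0.0884 d⁻¹ of the two together and the eta run at 0.549 d⁻¹. Taking twice the delta rate for this flask gives the time t to the wanted excess as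

t = 2.70 d

which is shorter than 5.0 d.

The forecast says yes, with a top of 99.5% (96% to 100%): “Excess should pass 90% near 2.5 d and approach 100%”.

    free catalyst + left-handed substrate ⇌ catalyst intermediate A (K = 569 M⁻¹, k = 0.771 M⁻¹ s⁻¹)
    free catalyst + right-handed substrate ⇌ catalyst intermediate B (K = 33.0 M⁻¹, k = 0.561 M⁻¹ s⁻¹)
    partner + catalyst intermediate A → free catalyst + left-handed product (k = 0.0104 M⁻¹ s⁻¹)
    partner + catalyst intermediate B → free catalyst + right-handed product (k = 0.00489 M⁻¹ s⁻¹)
    left-handed product ⇌ right-handed product (k = 3.17 × 10⁻⁶ s⁻¹)
    partner + precatalyst → free catalyst + spent reagent (k = 3.84 × 10⁻⁴ M⁻¹ s⁻¹)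
    partner + protic impurity → quenched reagent (k = 0.00202 M⁻¹ s⁻¹)

The flask gives yes, reaching 90% at 2.44 d, with a top of >99.9%. While left-handed substrate lasted, partner carried it through catalyst intermediate A, which held 53.8% of the catalyst at 0.500 d. At 2.50 d this flask held 2.03% left-handed against 44.3% right-handed substrate, so s reads 26.5 here. In the eta run at 1.67 d, s = 18.0 gives left-handed substrate 0.0161% beside a reading of 0%. With left-handed substrate at 0%, catalyst intermediate B carried right-handed substrate on, down to 34.7% at 5.00 d.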